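**Retrosynthetic overview**

- Locants: ring A is a1 (C=CH2), a2, a3, a4 (CHOH), a5 (CMe2), a6 (CH); the chain is C7=C8–C9(Me)=C10–C11H(OH); ring B is C12/C13 (oxirane), C14 (CHOH), C15 (C–CH2OH), C16 (=CH), C17 (CHOH). The strategy rests on the exocyclic methylene at a1 next to a6, which carries the E alkene C7=C8 conjugated with C9=C10. This 1,4-diene (a1=CH2 / C7=C8) is an Alder-ene retron, so ring A is opened at a1–a6 to an acyclic 1,7-enyne with a skipped a6=C7 / C9=C10 diene.
- The enyne is assembled by Julia–Kocienski olefination (a6=C7) of an α-quaternary aldehyde (a4 set by an enantioselective Mukaiyama aldol) with a Z-configured C7–C11 sulfone made from but-2-yn-1-ol.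
- C11–C12 is formed by adding a ring B alkenyllithium to the Z-dienal. The ring B piece is a quinone monoketal alcohol from 4-bromo-2,5-dimethoxybenzaldehyde, with C17 set by CBS reduction. Oxidation to the C11 ketone then allows enone epoxidation of C12=C13 without touching the diene; C11 and C14 are set by a hydroxyl-directed and a substrate-controlled reduction.
- Ring order: the ring B carbocycle is carried from the arene, ring A is closed in the key step, the oxirane is closed last.

Key step: step 13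

Remark: compound 30 is carried as both C11 epimers, because step 23 removes that stereocentre and step 26 sets it again; RA stands for the ring A unit (1S,3R)-3-[(tert-butyldimethylsilyl)oxy]-2,2-dimethyl-6-methylidenecyclohexyl.

**Route**

Step 1
Reactants: 1 but-2-yn-1-ol
Product: 3 (2Z)-3-iodobut-2-en-1-ol, via sodium alkenylaluminate 2 (not isolated)
Conditions: NaAlH2(OCH2CH2OMe)2, THF, 0 °C to rt; then I2, THF, −78 °C to rt
Reagents that add atoms: iodine, II; sodium bis(2-methoxyethoxy)aluminium hydride, [Na+].COCCO[AlH2-]OCCOC (aluminium in intermediate 2 only)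
Why: Hydroxyl-directed trans-hydroalumination of the propargylic alcohol puts aluminium on C3 inside a five-membered alkoxyaluminate, and iodinolysis with retention gives the Z iodide that later fixes the C9=C10 geometry (reduction–iodination of a propargylic alcohol).

Step 2
Reactants: 3 (2Z)-3-iodobut-2-en-1-ol
Product: 4 tert-butyl{[(2Z)-3-iodobut-2-en-1-yl]oxy}dimethylsilane
Conditions: TBSCl, imidazole, CH2Cl2, rt
Reagents that add atoms: tert-butyldimethylsilyl chloride, CC(C)(C)[Si](C)(C)Cl
Why: Imidazole-promoted silylation of the primary alcohol is routine and leaves the alkenyl iodide untouched.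

Step 3
Reactants: 4 tert-butyl{[(2Z)-3-iodobut-2-en-1-yl]oxy}dimethylsilane
Product: 5 tert-butyldimethyl{[(2Z)-3-methylpenta-2,4-dien-1-yl]oxy}silane
Conditions: CH2=CHSnBu3, Pd(PPh3)4 (5 mol %), DMF, 50 °C
Reagents that add atoms: tributyl(vinyl)stannane, C=C[Sn](CCCC)(CCCC)CCCC
Why: Stille coupling proceeds with retention at the alkenyl iodide, so the new vinyl group (C8=C7) stays cis to C11.

Step 4
Reactants: 5 tert-butyldimethyl{[(2Z)-3-methylpenta-2,4-dien-1-yl]oxy}silane
Product: 7 (3Z)-5-[(tert-butyldimethylsilyl)oxy]-3-methylpent-3-en-1-ol, via B-alkyl-9-BBN 6 (not isolated)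
Conditions: 9-BBN, THF, 0 °C to rt; then NaOH, H2O2, 0 °C
Reagents that add atoms: hydrogen peroxide, OO; 9-borabicyclo[3.3.1]nonane, [BH]1C2CCCC1CCC2 (boron in intermediate 6 only)
Why: Hydroboration–oxidation with the bulky 9-BBN places boron on the terminal carbon of the monosubstituted vinyl group and leaves the trisubstituted Z alkene, giving the primary C7 alcohol.

Step 5
Reactants: 7 (3Z)-5-[(tert-butyldimethylsilyl)oxy]-3-methylpent-3-en-1-ol
Product: 8 5-{[(3Z)-5-[(tert-butyldimethylsilyl)oxy]-3-methylpent-3-en-1-yl]sulfanyl}-1-phenyl-1H-tetrazole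
Conditions: 1-phenyl-1H-tetrazole-5-thiol, PPh3, DIAD, THF, 0 °C to rt
Reagents that add atoms: 1-phenyl-1H-tetrazole-5-thiol, Sc1nnnn1-c1ccccc1
Why: Mitsunobu thioetherification of an unhindered primary alcohol with the acidic heteroaryl thiol is reliable and does not affect the alkene geometry.

Step 6
Reactants: 8 5-{[(3Z)-5-[(tert-butyldimethylsilyl)oxy]-3-methylpent-3-en-1-yl]sulfanyl}-1-phenyl-1H-tetrazole
Product: 9 5-{[(3Z)-5-[(tert-butyldimethylsilyl)oxy]-3-methylpent-3-en-1-yl]sulfonyl}-1-phenyl-1H-tetrazole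
Conditions: (NH4)6Mo7O24·4H2O (10 mol %), 30% H2O2, EtOH, 0 °C to rt
Reagents that add atoms: hydrogen peroxide, OO
Why: Molybdate-catalysed peroxide oxidation takes the sulfide to the sulfone much faster than it epoxidizes a trisubstituted alkene.

Step 7
Reactants: 10 pent-4-yn-1-ol
Product: 11 pent-4-ynal
Conditions: (COCl)2, DMSO, CH2Cl2, −78 °C; then Et3N, −78 °C to 0 °C
Reagents that add atoms: none
Why: Swern oxidation gives the volatile aldehyde without over-oxidation, and it is used directly as a solution.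

Step 8
Reactants: 11 pent-4-ynal; 12 methyl trimethylsilyl dimethylketene acetal
Product: 13 methyl (3R)-3-hydroxy-2,2-dimethylhept-6-ynoate
Conditions: N-tosyl-L-valine, BH3·THF, CH2Cl2, 0 °C to rt; then 11 and 12, −78 °C; pH 7 buffer
Reagents that add atoms: none
Why: Enantioselective Mukaiyama aldol promoted by the stoichiometric N-tosyl-L-valine-derived oxazaborolidinone, in which the ketene acetal attacks the Si face of the boron-bound aldehyde and sets a4 as 3R.

Step 9
Reactants: 13 methyl (3R)-3-hydroxy-2,2-dimethylhept-6-ynoate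
Product: 14 methyl (3R)-3-[(tert-butyldimethylsilyl)oxy]-2,2-dimethylhept-6-ynoate
Conditions: TBSOTf, 2,6-lutidine, CH2Cl2, 0 °C
Reagents that add atoms: tert-butyldimethylsilyl trifluoromethanesulfonate, CC(C)(C)[Si](C)(C)OS(=O)(=O)C(F)(F)F
Why: The silyl triflate is needed to silylate the hindered neopentyl-type secondary alcohol, and the non-nucleophilic base leaves the ester and alkyne untouched.

Step 10
Reactants: 14 methyl (3R)-3-[(tert-butyldimethylsilyl)oxy]-2,2-dimethylhept-6-ynoate
Product: 15 (3R)-3-[(tert-butyldimethylsilyl)oxy]-2,2-dimethylhept-6-yn-1-ol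
Conditions: i-Bu2AlH (2.5 equiv), CH2Cl2, −78 °C to 0 °C; Rochelle salt
Reagents that add atoms: none
Why: Hydride reduction of the ester to the primary alcohol is clean at low temperature, where the terminal alkyne is not hydroaluminated.

Step 11
Reactants: 15 (3R)-3-[(tert-butyldimethylsilyl)oxy]-2,2-dimethylhept-6-yn-1-ol
Product: 16 (3R)-3-[(tert-butyldimethylsilyl)oxy]-2,2-dimethylhept-6-ynal
Conditions: Dess–Martin periodinane, CH2Cl2, rt
Reagents that add atoms: none
Why: Dess–Martin oxidation gives the non-enolizable α-quaternary aldehyde, so a4 cannot epimerize.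

Step 12
Reactants: 9 5-{[(3Z)-5-[(tert-butyldimethylsilyl)oxy]-3-methylpent-3-en-1-yl]sulfonyl}-1-phenyl-1H-tetrazole; 16 (3R)-3-[(tert-butyldimethylsilyl)oxy]-2,2-dimethylhept-6-ynal
Product: 18 (5R,7E,10Z)-5,12-bis[(tert-butyldimethylsilyl)oxy]-6,6,10-trimethyldodeca-7,10-dien-1-yne, via potassium sulfonyl carbanion 17 (not isolated)
Conditions: KN(SiMe3)2, DME, −60 °C; then 16, −60 °C to rt
Reagents that add atoms: potassium bis(trimethylsilyl)amide, C[Si](C)(C)[N-][Si](C)(C)C.[K+] (potassium in intermediate 17 only)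
Why: Julia–Kocienski olefination, in which the premetalated phenyltetrazolyl sulfone adds to the hindered non-enolizable aldehyde and Smiles rearrangement with loss of SO2 gives the E alkene a6=C7, while premetalation keeps free base away from the terminal alkyne.

Step 13
Reactants: 18 (5R,7E,10Z)-5,12-bis[(tert-butyldimethylsilyl)oxy]-6,6,10-trimethyldodeca-7,10-dien-1-yne
Product: 19 tert-butyl{[(1R,3S)-3-[(1E,3Z)-5-[(tert-butyldimethylsilyl)oxy]-3-methylpenta-1,3-dien-1-yl]-2,2-dimethyl-4-methylidenecyclohexyl]oxy}dimethylsilane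
Conditions: Pd(OAc)2 (5 mol %), PPh3 (10 mol %), AcOH (20 mol %), toluene, 60 °C
Reagents that add atoms: none
Why: Pd(OAc)2 is reduced by PPh3 to zerovalent palladium, which adds AcOH to give HPd(OAc) (divalent palladium); this hydride adds syn across the terminal alkyne with palladium on a1, the alkenylpalladium inserts the a6=C7 alkene, and syn β-hydride elimination of a C8 hydrogen releases the diene and regenerates the hydride. The closest known reaction type is the palladium-catalysed Alder-ene cycloisomerization of 1,6- and 1,7-enynes to 1,4-dienes. Ring A closes by 6-exo-trig carbopalladation, which forms the a1–a6 bond. The new a6 stereocentre is controlled by the a4 silyloxy stereocentre through a chair-like insertion transition state with the OTBS group and the C7 alkenyl arm both equatorial, which should give the cis (1R,3S) isomer, and the a5 gem-dimethyl group favours the folded reactive conformer. The step needs palladium on a1 (secured by the terminal alkyne), elimination towards C8 and not a6 (the C8 hydrogens are allylic to C9=C10 and lead to the conjugated diene, whereas the a6 hydrogen is tertiary and flanked by the quaternary a5), E geometry at C7=C8 (syn elimination from the rotamer with C9 anti to the ring) and an untouched Z alkene at C9=C10 (low acid loading and moderate temperature limit re-addition of the hydride to the diene).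

Step 14
Reactants: 19 tert-butyl{[(1R,3S)-3-[(1E,3Z)-5-[(tert-butyldimethylsilyl)oxy]-3-methylpenta-1,3-dien-1-yl]-2,2-dimethyl-4-methylidenecyclohexyl]oxy}dimethylsilane
Product: 20 (2Z,4E)-3-methyl-5-RA-penta-2,4-dien-1-ol
Conditions: HF·pyridine, pyridine, THF, 0 °C
Reagents that add atoms: none
Why: Fluoride-mediated desilylation is much faster at the unhindered primary allylic silyl ether than at the neopentyl-type secondary ether on a4, so only the C11 hydroxyl is freed.

Step 15
Reactants: 20 (2Z,4E)-3-methyl-5-RA-penta-2,4-dien-1-ol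
Product: 21 (2Z,4E)-3-methyl-5-RA-penta-2,4-dienal
Conditions: MnO2, CH2Cl2, rt
Reagents that add atoms: none
Why: MnO2 oxidizes the allylic alcohol under neutral conditions, which should preserve the Z geometry of the enal.

Step 16
Reactants: 22 4-bromo-2,5-dimethoxybenzaldehyde
Product: 23 (4-bromo-2,5-dimethoxyphenyl)methanol
Conditions: NaBH4, MeOH, 0 °C
Reagents that add atoms: none
Why: Borohydride reduction of the aryl aldehyde is chemoselective and leaves the aryl bromide intact.

Step 17
Reactants: 23 (4-bromo-2,5-dimethoxyphenyl)methanol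
Product: 24 [(4-bromo-2,5-dimethoxybenzyl)oxy]tri(propan-2-yl)silane
Conditions: TIPSCl, imidazole, DMF, rt
Reagents that add atoms: triisopropylsilyl chloride, CC(C)[Si](Cl)(C(C)C)C(C)C
Why: Silylation with the base- and acid-stable triisopropylsilyl group protects the future C15 hydroxymethyl through the electrolysis, the hydrolyses and the organolithium step.

Step 18
Reactants: 24 [(4-bromo-2,5-dimethoxybenzyl)oxy]tri(propan-2-yl)silane
Product: 25 [(4-bromo-3,3,6,6-tetramethoxycyclohexa-1,4-dien-1-yl)methoxy]tri(propan-2-yl)silane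
Conditions: Pt anode, Pt cathode, 1% KOH in MeOH, 0 °C, constant current
Reagents that add atoms: methanol, CO
Why: Anodic bis-methoxylation of a 1,4-dimethoxyarene (two-electron oxidation with methanol capture at both methoxy-bearing carbons) is the standard entry to quinone bisketals and tolerates the aryl bromide and the silyl ether.

Step 19
Reactants: 25 [(4-bromo-3,3,6,6-tetramethoxycyclohexa-1,4-dien-1-yl)methoxy]tri(propan-2-yl)silane
Product: 26 2-bromo-4,4-dimethoxy-5-{[(triisopropylsilyl)oxy]methyl}cyclohexa-2,5-dien-1-one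
Conditions: AcOH, H2O, acetone, 0 °C to rt
Reagents that add atoms: water, O
Why: Acid-catalysed monohydrolysis of the bisketal, in which ionization of the C17 ketal gives an alkoxyallyl cation with its charge on the alkyl-substituted C15 and on C13 but not on the bromine-bearing C12, so the carbonyl appears next to the C–Br carbon and the monoketal resists further hydrolysis.

Step 20
Reactants: 26 2-bromo-4,4-dimethoxy-5-{[(triisopropylsilyl)oxy]methyl}cyclohexa-2,5-dien-1-one
Product: 27 (1S)-2-bromo-4,4-dimethoxy-5-{[(triisopropylsilyl)oxy]methyl}cyclohexa-2,5-dien-1-ol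
Conditions: (R)-1-methyl-3,3-diphenyltetrahydro-1H,3H-pyrrolo[1,2-c][1,3,2]oxazaborole (20 mol %), catecholborane, toluene, −78 °C
Reagents that add atoms: none
Why: Corey–Bakshi–Shibata reduction, in which the ketone binds the (R)-oxazaborolidine–borane complex with the bromine-bearing alkenyl arm as the large group, so hydride is delivered to the face that gives the 1S alcohol (C17 S) by 1,2-reduction.

Step 21
Reactants: 27 (1S)-2-bromo-4,4-dimethoxy-5-{[(triisopropylsilyl)oxy]methyl}cyclohexa-2,5-dien-1-ol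
Product: 28 triethyl{[(1S)-2-bromo-4,4-dimethoxy-5-{[(triisopropylsilyl)oxy]methyl}cyclohexa-2,5-dien-1-yl]oxy}silane
Conditions: TESCl, imidazole, DMF, 0 °C
Reagents that add atoms: triethylsilyl chloride, CC[Si](Cl)(CC)CC
Why: Silylation under basic conditions avoids the acid-promoted aromatization of the dienol ketal and installs a group that can later be removed in the presence of the TBS and TIPS ethers.

Step 22
Reactants: 28 triethyl{[(1S)-2-bromo-4,4-dimethoxy-5-{[(triisopropylsilyl)oxy]methyl}cyclohexa-2,5-dien-1-yl]oxy}silane; 21 (2Z,4E)-3-methyl-5-RA-penta-2,4-dienal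
Product: 30 C11 carbinol (11RS,17S) (2Z,4E)-1-[(6S)-3,3-dimethoxy-6-[(triethylsilyl)oxy]-4-{[(triisopropylsilyl)oxy]methyl}cyclohexa-1,4-dien-1-yl]-3-methyl-5-RA-penta-2,4-dien-1-ol, via alkenyllithium 29 (not isolated)
Conditions: t-BuLi (2 equiv), Et2O, −78 °C; then 21, −78 °C
Reagents that add atoms: tert-butyllithium, [Li]C(C)(C)C (lithium in intermediate 29 only)
Why: Bromine–lithium exchange gives the alkenyllithium, which adds 1,2 to the enal and forms the C11–C12 bond; C11 forms as both epimers, which is harmless because the next step removes that stereocentre.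

Step 23
Reactants: 30 C11 carbinol (11RS,17S)
Product: 31 C11 ketone (17S) (2Z,4E)-1-[(6S)-3,3-dimethoxy-6-[(triethylsilyl)oxy]-4-{[(triisopropylsilyl)oxy]methyl}cyclohexa-1,4-dien-1-yl]-3-methyl-5-RA-penta-2,4-dien-1-one
Conditions: Dess–Martin periodinane, pyridine, CH2Cl2, 0 °C
Reagents that add atoms: none
Why: Dess–Martin oxidation of the bis-allylic alcohol under buffered conditions converges both epimers on one cross-conjugated ketone without acid that would aromatize ring B.

Step 24
Reactants: 31 C11 ketone (17S)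
Product: 32 epoxy ketone (12S,13R,17S), that is 31 with a 12,13-oxirane trans to the C17 triethylsilyloxy group
Conditions: t-BuOOH (anhydrous, in decane), DBU, CH2Cl2, 0 °C
Reagents that add atoms: tert-butyl hydroperoxide, CC(C)(C)OO
Why: Nucleophilic (Weitz–Scheffer) epoxidation, in which the peroxide adds to C13, the unhindered β-carbon of the C11 ketone, and the enolate closes the oxirane at C12 on the ring face opposite the C17 silyloxy group, while the non-activated exocyclic alkene stays inert and attack at the β,β-disubstituted C9 or at C7 is expected to be slower.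

Step 25
Reactants: 32 epoxy ketone (12S,13R,17S)
Product: 33 β-hydroxy ketone (12R,13R,17S), that is 32 with a free C17 hydroxyl
Conditions: HF·pyridine, pyridine, THF, 0 °C
Reagents that add atoms: none
Why: The secondary triethylsilyl ether is cleaved by buffered fluoride far faster than the hindered TBS ether on a4 and the primary triisopropylsilyl ether, which frees the hydroxyl that directs the next reduction.

Step 26
Reactants: 33 β-hydroxy ketone (12R,13R,17S)
Product: 34 anti-diol (11S,12R,13R,17S), that is 33 with the C11 ketone reduced to the 11S alcohol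
Conditions: Me4NBH(OAc)3, MeCN/AcOH, −35 °C
Reagents that add atoms: none
Why: Evans–Saksena reduction, in which the C17 hydroxyl exchanges onto boron and delivers hydride intramolecularly through a chair-like six-membered transition state with the dienyl group equatorial, which gives the 1,3-anti diol and therefore 11S.

Step 27
Reactants: 34 anti-diol (11S,12R,13R,17S)
Product: 35 C14 enone (11S,12R,13R,17S), that is 34 with the C14 dimethyl ketal converted into the ketone
Conditions: pyridinium p-toluenesulfonate, acetone/H2O, rt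
Reagents that add atoms: water, O
Why: Acid-catalysed ketal hydrolysis, in which the C14 ketal ionizes to an oxocarbenium ion stabilized by the C15=C16 alkene, so mild pyridinium catalysis should suffice and spare the oxirane and the silyl ethers.

Step 28
Reactants: 35 C14 enone (11S,12R,13R,17S)
Product: 36 triol (11S,12R,13S,14R,17S), that is the target carrying TBS on the a4 oxygen and TIPS on the C15 hydroxymethyl oxygen
Conditions: NaBH4, CeCl3·7H2O, MeOH, −78 °C
Reagents that add atoms: none
Why: Luche reduction, in which CeCl3 (trivalent cerium) secures 1,2-reduction and hydride adds to C14 from the oxirane face because the C11 side chain on C12 (cis-1,3 to C14) shields the other face, giving the 14R alcohol trans to the epoxide.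

Step 29
Reactants: 36 triol (11S,12R,13S,14R,17S)
Product: 37 (1R,2S,5R,6S)-1-[(1S,2Z,4E)-1-hydroxy-5-[(1S,3R)-3-hydroxy-2,2-dimethyl-6-methylidenecyclohexyl]-3-methylpenta-2,4-dien-1-yl]-4-(hydroxymethyl)-7-oxabicyclo[4.1.0]hept-3-ene-2,5-diol (CNP0357844.1)
Conditions: HF·pyridine, pyridine, THF, 0 °C to rt
Reagents that add atoms: none
Why: Pyridine-buffered fluoride cleaves the remaining TBS and TIPS ethers without the base that could trigger epoxide migration, and no stereocentre is touched.

**Compound list**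

1 | but-2-yn-1-ol | CC#CCO | starting material
2 | sodium alkenylaluminate (cyclic alkoxy(alkenyl)aluminate from 1, aluminium on C3 cis to CH2O) | [Na+].COCCO[Al-]1(OCCOC)OC/C=C1/C | intermediate
3 | (2Z)-3-iodobut-2-en-1-ol | C/C(I)=C/CO | intermediate
4 | tert-butyl{[(2Z)-3-iodobut-2-en-1-yl]oxy}dimethylsilane | C/C(I)=C/CO[Si](C)(C)C(C)(C)C | intermediate
5 | tert-butyldimethyl{[(2Z)-3-methylpenta-2,4-dien-1-yl]oxy}silane | C=C/C(C)=C\CO[Si](C)(C)C(C)(C)C | intermediate
6 | B-alkyl-9-BBN, 9-[(3Z)-5-[(tert-butyldimethylsilyl)oxy]-3-methylpent-3-en-1-yl]-9-borabicyclo[3.3.1]nonane | CC(C)(C)[Si](C)(C)OC/C=C(C)\CCB1C2CCCC1CCC2 | intermediate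
7 | (3Z)-5-[(tert-butyldimethylsilyl)oxy]-3-methylpent-3-en-1-ol | OCC/C(C)=C\CO[Si](C)(C)C(C)(C)C | intermediate
8 | 5-{[(3Z)-5-[(tert-butyldimethylsilyl)oxy]-3-methylpent-3-en-1-yl]sulfanyl}-1-phenyl-1H-tetrazole | CC(C)(C)[Si](C)(C)OC/C=C(C)\CCSc1nnnn1-c1ccccc1 | intermediate
9 | 5-{[(3Z)-5-[(tert-butyldimethylsilyl)oxy]-3-methylpent-3-en-1-yl]sulfonyl}-1-phenyl-1H-tetrazole | CC(C)(C)[Si](C)(C)OC/C=C(C)\CCS(=O)(=O)c1nnnn1-c1ccccc1 | intermediate
10 | pent-4-yn-1-ol | C#CCCCO | starting material
11 | pent-4-ynal | C#CCCC=O | intermediate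
12 | methyl trimethylsilyl dimethylketene acetal | COC(O[Si](C)(C)C)=C(C)C | starting material
13 | methyl (3R)-3-hydroxy-2,2-dimethylhept-6-ynoate | C#CCC[C@@H](O)C(C)(C)C(=O)OC | intermediate
14 | methyl (3R)-3-[(tert-butyldimethylsilyl)oxy]-2,2-dimethylhept-6-ynoate | C#CCC[C@@H](O[Si](C)(C)C(C)(C)C)C(C)(C)C(=O)OC | intermediate
15 | (3R)-3-[(tert-butyldimethylsilyl)oxy]-2,2-dimethylhept-6-yn-1-ol | C#CCC[C@@H](O[Si](C)(C)C(C)(C)C)C(C)(C)CO | intermediate
16 | (3R)-3-[(tert-butyldimethylsilyl)oxy]-2,2-dimethylhept-6-ynal | C#CCC[C@@H](O[Si](C)(C)C(C)(C)C)C(C)(C)C=O | intermediate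
17 | potassium sulfonyl carbanion of 9 | [K+].CC(C)(C)[Si](C)(C)OC/C=C(C)\C[CH-]S(=O)(=O)c1nnnn1-c1ccccc1 | intermediate
18 | (5R,7E,10Z)-5,12-bis[(tert-butyldimethylsilyl)oxy]-6,6,10-trimethyldodeca-7,10-dien-1-yne | C#CCC[C@@H](O[Si](C)(C)C(C)(C)C)C(C)(C)/C=C/C/C(C)=C\CO[Si](C)(C)C(C)(C)C | intermediate
19 | tert-butyl{[(1R,3S)-3-[(1E,3Z)-5-[(tert-butyldimethylsilyl)oxy]-3-methylpenta-1,3-dien-1-yl]-2,2-dimethyl-4-methylidenecyclohexyl]oxy}dimethylsilane | C=C1CC[C@@H](O[Si](C)(C)C(C)(C)C)C(C)(C)[C@H]1/C=C/C(C)=C\CO[Si](C)(C)C(C)(C)C | intermediate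
20 | (2Z,4E)-5-[(1S,3R)-3-[(tert-butyldimethylsilyl)oxy]-2,2-dimethyl-6-methylidenecyclohexyl]-3-methylpenta-2,4-dien-1-ol | C=C1CC[C@@H](O[Si](C)(C)C(C)(C)C)C(C)(C)[C@H]1/C=C/C(C)=C\CO | intermediate
21 | (2Z,4E)-5-[(1S,3R)-3-[(tert-butyldimethylsilyl)oxy]-2,2-dimethyl-6-methylidenecyclohexyl]-3-methylpenta-2,4-dienal | C=C1CC[C@@H](O[Si](C)(C)C(C)(C)C)C(C)(C)[C@H]1/C=C/C(C)=C\C=O | intermediate
22 | 4-bromo-2,5-dimethoxybenzaldehyde | COc1cc(C=O)c(OC)cc1Br | starting material
23 | (4-bromo-2,5-dimethoxyphenyl)methanol | COc1cc(CO)c(OC)cc1Br | intermediate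
24 | [(4-bromo-2,5-dimethoxybenzyl)oxy]tri(propan-2-yl)silane | COc1cc(CO[Si](C(C)C)(C(C)C)C(C)C)c(OC)cc1Br | intermediate
25 | [(4-bromo-3,3,6,6-tetramethoxycyclohexa-1,4-dien-1-yl)methoxy]tri(propan-2-yl)silane | COC1(OC)C=C(Br)C(OC)(OC)C=C1CO[Si](C(C)C)(C(C)C)C(C)C | intermediate
26 | 2-bromo-4,4-dimethoxy-5-{[(triisopropylsilyl)oxy]methyl}cyclohexa-2,5-dien-1-one | O=C1C=C(CO[Si](C(C)C)(C(C)C)C(C)C)C(OC)(OC)C=C1Br | intermediate
27 | (1S)-2-bromo-4,4-dimethoxy-5-{[(triisopropylsilyl)oxy]methyl}cyclohexa-2,5-dien-1-ol | BrC1=CC(OC)(OC)C(CO[Si](C(C)C)(C(C)C)C(C)C)=C[C@@H]1O | intermediate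
28 | triethyl{[(1S)-2-bromo-4,4-dimethoxy-5-{[(triisopropylsilyl)oxy]methyl}cyclohexa-2,5-dien-1-yl]oxy}silane | BrC1=CC(OC)(OC)C(CO[Si](C(C)C)(C(C)C)C(C)C)=C[C@@H]1O[Si](CC)(CC)CC | intermediate
29 | alkenyllithium from 28 (lithium on C12) | [Li]C1=CC(OC)(OC)C(CO[Si](C(C)C)(C(C)C)C(C)C)=C[C@@H]1O[Si](CC)(CC)CC | intermediate
30 | C11 carbinol (11RS,17S), ring A dienyl–CH(OH)–ring B bisallylic alcohol | C=C1CC[C@@H](O[Si](C)(C)C(C)(C)C)C(C)(C)[C@H]1/C=C/C(C)=C\C(O)C1=CC(OC)(OC)C(CO[Si](C(C)C)(C(C)C)C(C)C)=C[C@@H]1O[Si](CC)(CC)CC | intermediate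
31 | C11 ketone (17S), cross-conjugated dienone | C=C1CC[C@@H](O[Si](C)(C)C(C)(C)C)C(C)(C)[C@H]1/C=C/C(C)=C\C(=O)C1=CC(OC)(OC)C(CO[Si](C(C)C)(C(C)C)C(C)C)=C[C@@H]1O[Si](CC)(CC)CC | intermediate
32 | epoxy ketone (12S,13R,17S), 12,13-oxirane trans to the C17 triethylsilyloxy group | C=C1CC[C@@H](O[Si](C)(C)C(C)(C)C)C(C)(C)[C@H]1/C=C/C(C)=C\C(=O)[C@]12O[C@H]1C(OC)(OC)C(CO[Si](C(C)C)(C(C)C)C(C)C)=C[C@@H]2O[Si](CC)(CC)CC | intermediate
33 | β-hydroxy ketone (12R,13R,17S), free C17 hydroxyl | C=C1CC[C@@H](O[Si](C)(C)C(C)(C)C)C(C)(C)[C@H]1/C=C/C(C)=C\C(=O)[C@]12O[C@H]1C(OC)(OC)C(CO[Si](C(C)C)(C(C)C)C(C)C)=C[C@@H]2O | intermediate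
34 | anti-diol (11S,12R,13R,17S), C14 dimethyl ketal | C=C1CC[C@@H](O[Si](C)(C)C(C)(C)C)C(C)(C)[C@H]1/C=C/C(C)=C\[C@H](O)[C@]12O[C@H]1C(OC)(OC)C(CO[Si](C(C)C)(C(C)C)C(C)C)=C[C@@H]2O | intermediate
35 | C14 enone (11S,12R,13R,17S) | C=C1CC[C@@H](O[Si](C)(C)C(C)(C)C)C(C)(C)[C@H]1/C=C/C(C)=C\[C@H](O)[C@]12O[C@H]1C(=O)C(CO[Si](C(C)C)(C(C)C)C(C)C)=C[C@@H]2O | intermediate
36 | triol (11S,12R,13S,14R,17S), a4 TBS ether and C15 CH2O–TIPS ether of the target | C=C1CC[C@@H](O[Si](C)(C)C(C)(C)C)C(C)(C)[C@H]1/C=C/C(C)=C\[C@H](O)[C@]12O[C@H]1[C@H](O)C(CO[Si](C(C)C)(C(C)C)C(C)C)=C[C@@H]2O | intermediate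
37 | (1R,2S,5R,6S)-1-[(1S,2Z,4E)-1-hydroxy-5-[(1S,3R)-3-hydroxy-2,2-dimethyl-6-methylidenecyclohexyl]-3-methylpenta-2,4-dien-1-yl]-4-(hydroxymethyl)-7-oxabicyclo[4.1.0]hept-3-ene-2,5-diol | C=C1CC[C@@H](O)C(C)(C)[C@H]1/C=C/C(C)=C\[C@H](O)[C@]12O[C@H]1[C@H](O)C(CO)=C[C@@H]2O | target

**Step count and risks**

Total step count: 29. Longest linear sequence: 18 steps (steps 1–6, 12–15 and 22–29, from but-2-yn-1-ol).

Steps most likely to fail:

1. Step 13 (key step). The hydridopalladium species may add to the alkyne with the reverse orientation, may eliminate towards a6 to give the 1,3-diene, or may re-add to the product diene and scramble the Z alkene C9=C10. The fallback sets out from 18 and separates alkyne activation from ring closure. Molybdenum-catalysed Markovnikov hydrostannation (Bu3SnH, Mo(CO)3(CNt-Bu)3, zerovalent molybdenum, THF, 55 °C) should give the 2-stannyl-1-alkene F1. Iodine in CH2Cl2 at 0 °C converts it into the 2-iodo-1-alkene F2. A 6-exo Heck cyclization (Pd(OAc)2, PPh3, Ag2CO3, MeCN, 60 °C), in which the silver base traps the hydride, then comes back to the route at 19.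

2. Step 24. The peroxide may add at the dienyl terminus C7, may attack the ring face syn to the silyloxy group, or the base may isomerize the Z enone. The fallback sets out from 30 and replaces the enone epoxidation by a reagent-controlled electrophilic one at the carbinol stage. Sharpless epoxidation under kinetic-resolution conditions (Ti(Oi-Pr)4, L-(+)-diisopropyl tartrate, t-BuOOH, 4 Å sieves, CH2Cl2, −20 °C) should epoxidize only the 11S epimer at C12=C13, giving the erythro epoxy alcohol F3; the Z-configured allylic alkene C9=C10 belongs to the slow substrate class. The unreacted 11R epimer is separated. Removal of the triethylsilyl group from F3 with HF·pyridine comes back to the route at 34.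

3. Step 20. Facial discrimination between the two alkenyl arms of the cross-conjugated ketone may be poor, or conjugate reduction may compete. The fallback sets out from 26. Luche reduction (NaBH4, CeCl3·7H2O, MeOH, −78 °C) gives the racemic alcohol F4. Lipase-catalysed acylation (Burkholderia cepacia lipase, vinyl acetate, t-BuOMe) is expected to acetylate the R enantiomer to the R acetate F5 and to leave the S alcohol, which is 27, where the route is rejoined.

Further compounds
F1 | step 13 | tributyl[(5R,7E,10Z)-5,12-bis[(tert-butyldimethylsilyl)oxy]-6,6,10-trimethyldodeca-1,7,10-trien-2-yl]stannane | C=C([Sn](CCCC)(CCCC)CCCC)CC[C@@H](O[Si](C)(C)C(C)(C)C)C(C)(C)/C=C/C/C(C)=C\CO[Si](C)(C)C(C)(C)C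
F2 | step 13 | (5R,7E,10Z)-5,12-bis[(tert-butyldimethylsilyl)oxy]-2-iodo-6,6,10-trimethyldodeca-1,7,10-triene | C=C(I)CC[C@@H](O[Si](C)(C)C(C)(C)C)C(C)(C)/C=C/C/C(C)=C\CO[Si](C)(C)C(C)(C)C
F3 | step 24 | erythro epoxy alcohol (11S), C17 triethylsilyl ether of 34 | C=C1CC[C@@H](O[Si](C)(C)C(C)(C)C)C(C)(C)[C@H]1/C=C/C(C)=C\[C@H](O)[C@]12O[C@H]1C(OC)(OC)C(CO[Si](C(C)C)(C(C)C)C(C)C)=C[C@@H]2O[Si](CC)(CC)CC
F4 | step 20 | racemic 2-bromo-4,4-dimethoxy-5-{[(triisopropylsilyl)oxy]methyl}cyclohexa-2,5-dien-1-ol | BrC1=CC(OC)(OC)C(CO[Si](C(C)C)(C(C)C)C(C)C)=CC1O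
F5 | step 20 | (1R)-2-bromo-4,4-dimethoxy-5-{[(triisopropylsilyl)oxy]methyl}cyclohexa-2,5-dien-1-yl acetate | BrC1=CC(OC)(OC)C(CO[Si](C(C)C)(C(C)C)C(C)C)=C[C@H]1OC(C)=O
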